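**Retrosynthetic overview**
1. The acid comes from the corresponding aldehyde by oxidation. The C4–C5 bond between the two quaternary carbons comes from a Claisen [3,3] shift of a 1‑alkenyl‑tetrahydrocyclopenta[c]pyran.
2. That oxabicycle comes from an intramolecular inverse‑demand oxa‑Diels–Alder reaction of an acyclic (2E,4Z)‑hexaenal. The enal O=C–C=C is the 4π partner and the nearest trisubstituted C=C is the 2π partner. Cyclopentene and dihydropyran close together (bonds C3a–C7a and C7–O), and the pyran is then traded for the cyclohexene in the same flask.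
3. The hexaenal comes from a (Z)‑vinyl iodide and 3‑(dimethylamino)‑2‑methylacrolein. The vinyl iodide comes from an α‑methyl β,γ‑unsaturated aldehyde by iodo‑olefination.
4. That aldehyde comes from an achiral phenylpentaene with CO/H2. This asymmetric hydroformylation sets the only stereocentre present before the cyclisation.
5. The pentaene comes from acrolein, two equivalents of Ph3P=C(Me)CHO and diethyl cinnamylphosphonate.

Assumption: (R,R,R)‑BisDiazaphos is taken to give the (S)‑aldehyde. If the sense of induction is the reverse, the (S,S,S)‑ligand is used and nothing else changes.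

**Step 1**
Reactants: 1 acrolein; 2 2‑(triphenylphosphoranylidene)propanal
Product: 3 (2E)‑2‑methylpenta‑2,4‑dienal
Conditions: 1 (3 equiv), CH2Cl2, hydroquinone (cat.), 40 °C
Reagents that add atoms: none
Why: Wittig olefination with a stabilised formyl ylide gives the E‑trisubstituted enal, and the excess of the far more electrophilic acrolein suppresses a second homologation.

**Step 2**
Reactants: 3 (2E)‑2‑methylpenta‑2,4‑dienal; 2 2‑(triphenylphosphoranylidene)propanal
Product: 4 (2E,4E)‑2,4‑dimethylhepta‑2,4,6‑trienal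
Conditions: 2 (1.3 equiv), PhMe, BHT (cat.), 100 °C
Reagents that add atoms: none
Why: A second E‑selective Wittig olefination of the same type needs heat for the less electrophilic dienal, and it stops there because the trienal is less reactive still.

**Step 3**
Reactants: 4 (2E,4E)‑2,4‑dimethylhepta‑2,4,6‑trienal; 5 diethyl [(E)‑3‑phenylprop‑2‑enyl]phosphonate
Product: 6 [(1E,3E,5E,7E)‑5,7‑dimethyldeca‑1,3,5,7,9‑pentaenyl]benzene
Conditions: 5, LiHMDS, THF, −78 °C; then 4, −78 → 0 °C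
Reagents that add atoms: none
Why: Horner–Wadsworth–Emmons olefination with the allylic phosphonate anion forms the new disubstituted C=C as the E isomer and completes the conjugated chain.

**Step 4**
Reactants: 6 [(1E,3E,5E,7E)‑5,7‑dimethyldeca‑1,3,5,7,9‑pentaenyl]benzene
Product: 7 (2S,3E,5E,7E,9E)‑2,4,6‑trimethyl‑10‑phenyldeca‑3,5,7,9‑tetraenal
Conditions: Rh(acac)(CO)2 (1 mol %), (R,R,R)‑BisDiazaphos (1.2 mol %), CO/H2 (1:1, 10 bar), PhMe, 40 °C; used crude
Reagents that add atoms: carbon monoxide, [C-]#[O+]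
Why: In this Rh‑catalysed asymmetric hydroformylation of a terminal 1,3‑diene, Rh–H adds only to the monosubstituted C=C, the η3‑allyl is carbonylated at the secondary carbon (branched 1,2‑product), and the chiral diazaphospholane sets the methyl‑bearing centre as S while the internal alkenes stay inert.

**Step 5**
Reactants: 7 (2S,3E,5E,7E,9E)‑2,4,6‑trimethyl‑10‑phenyldeca‑3,5,7,9‑tetraenal; 8 propyltriphenylphosphonium bromide
Product: 12 [(1E,3E,5E,7E,9S,10Z)‑11‑iodo‑5,7,9‑trimethyltrideca‑1,3,5,7,10‑pentaenyl]benzene, via propylidene ylide 9 (not isolated), via iodophosphonium iodide 10 (not isolated), via iodo ylide 11 (not isolated)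
Conditions: 8, n‑BuLi, THF, 0 °C; I2, −78 °C; NaHMDS, −20 °C; then 7, −78 °C
Reagents that add atoms: iodine, II
Why: In this Stork–Zhao type Wittig olefination the α‑iodo ylide adds under kinetic control at −78 °C to give the Z‑iodoalkene (iodine cis to the chain) faster than it enolises the aldehyde, so the stereocentre is kept.

**Step 6**
Reactants: 12 [(1E,3E,5E,7E,9S,10Z)‑11‑iodo‑5,7,9‑trimethyltrideca‑1,3,5,7,10‑pentaenyl]benzene; 13 (E)‑3‑(dimethylamino)‑2‑methylprop‑2‑enal
Product: 16 (2E,4Z,6S,7E,9E,11E,13E)‑4‑ethyl‑2,6,8,10‑tetramethyl‑14‑phenyltetradeca‑2,4,7,9,11,13‑hexaenal, via vinyllithium 14 (not isolated), via amino alkoxide 15 (not isolated)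
Conditions: t‑BuLi (2 equiv), Et2O, −78 °C; 13, −78 → 0 °C; 1 M aq. HCl, 0 °C
Reagents that add atoms: water, O
Why: Iodine–lithium exchange keeps the alkene geometry, the vinyllithium adds 1,2 to the vinylogous formamide, and acid then expels dimethylamine with allylic transposition (vinylogous formylation) to give the E‑2‑methylenal, the amine being removed as its salt before it can racemise C6.

**Step 7**
Reactants: 16 (2E,4Z,6S,7E,9E,11E,13E)‑4‑ethyl‑2,6,8,10‑tetramethyl‑14‑phenyltetradeca‑2,4,7,9,11,13‑hexaenal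
Product: 18 (1R,3aR,4R,5S,7aS)‑3‑ethyl‑1,4,5,7‑tetramethyl‑5‑[(1E,3E)‑4‑phenylbuta‑1,3‑dienyl]‑3a,4,5,7a‑tetrahydro‑1H‑indene‑4‑carbaldehyde, via oxabicyclic dihydropyran 17 (not isolated)
Conditions: Eu(fod)3 (10 mol %), BHT (cat.), PhMe (0.01 M), 70 °C, dark
Reagents that add atoms: none
Why: Proposed new method: the Eu‑bound enal O=C1–C2=C3 acts as a 1‑oxadiene and adds suprafacially across the electron‑rich C7=C8 bond (new bonds C3–C7 and O–C8) through the carbonyl‑endo, trans‑fused array, in which H‑6 eclipses the C8 methyl to avoid A1,3 strain, so the tether reaches the face anti to the C6 methyl, closing cyclopentene and dihydropyran together and fixing three centres; the resulting 2‑alkenyl‑dihydropyran then undergoes a boat Claisen [3,3] shift (C2–C10) in which the ring‑locked enol ether and the E‑C9=C10 geometry relay the C8 configuration to both quaternary carbons; O–C8 closure should be faster than direct formation of the congested C2–C10 bond, and any direct all‑carbon [4+2] through the same endo array gives the same aldehyde; the closest known types are lanthanide‑catalysed inverse‑demand hetero‑Diels–Alder reactions of enals, Tietze‑type intramolecular oxadiene cycloadditions and the Büchi dihydropyran‑to‑cyclohexene Claisen rearrangement.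

**Step 8**
Reactants: 18 (1R,3aR,4R,5S,7aS)‑3‑ethyl‑1,4,5,7‑tetramethyl‑5‑[(1E,3E)‑4‑phenylbuta‑1,3‑dienyl]‑3a,4,5,7a‑tetrahydro‑1H‑indene‑4‑carbaldehyde
Product: 19 22‑nor‑zyggomphic acid B
Conditions: NaClO2, NaH2PO4, 2‑methyl‑2‑butene (excess), t‑BuOH/H2O, 0 °C → rt
Reagents that add atoms: sodium chlorite, [Na+].[O-]Cl=O
Why: Pinnick oxidation converts even a fully substituted neopentyl aldehyde to the acid, the alkene scavenger removes HOCl before it can touch the diene, and no stereocentre is affected.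

**Compound list**
1 | acrolein | C=CC=O | starting material
2 | 2‑(triphenylphosphoranylidene)propanal | CC(C=O)=P(c1ccccc1)(c1ccccc1)c1ccccc1 | starting material
3 | (2E)‑2‑methylpenta‑2,4‑dienal | C=C/C=C(\C)C=O | intermediate
4 | (2E,4E)‑2,4‑dimethylhepta‑2,4,6‑trienal | C=C/C=C(\C)/C=C(\C)C=O | intermediate
5 | diethyl [(E)‑3‑phenylprop‑2‑enyl]phosphonate | CCOP(=O)(C/C=C/c1ccccc1)OCC | starting material
6 | [(1E,3E,5E,7E)‑5,7‑dimethyldeca‑1,3,5,7,9‑pentaenyl]benzene | C=C/C=C(\C)/C=C(\C)/C=C/C=C/c1ccccc1 | intermediate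
7 | (2S,3E,5E,7E,9E)‑2,4,6‑trimethyl‑10‑phenyldeca‑3,5,7,9‑tetraenal | O=C[C@@H](C)/C=C(\C)/C=C(\C)/C=C/C=C/c1ccccc1 | intermediate
8 | propyltriphenylphosphonium bromide | CCC[P+](c1ccccc1)(c1ccccc1)c1ccccc1.[Br-] | starting material
9 | propylidenetriphenylphosphorane (not isolated) | CCC=P(c1ccccc1)(c1ccccc1)c1ccccc1 | intermediate
10 | (1‑iodopropyl)triphenylphosphonium iodide (not isolated) | CCC(I)[P+](c1ccccc1)(c1ccccc1)c1ccccc1.[I-] | intermediate
11 | (1‑iodopropylidene)triphenylphosphorane (not isolated) | CCC(I)=P(c1ccccc1)(c1ccccc1)c1ccccc1 | intermediate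
12 | [(1E,3E,5E,7E,9S,10Z)‑11‑iodo‑5,7,9‑trimethyltrideca‑1,3,5,7,10‑pentaenyl]benzene | CC/C(I)=C/[C@@H](C)/C=C(\C)/C=C(\C)/C=C/C=C/c1ccccc1 | intermediate
13 | (E)‑3‑(dimethylamino)‑2‑methylprop‑2‑enal | CN(C)/C=C(\C)C=O | starting material
14 | vinyllithium from 12, Li in place of I with retention (not isolated) | [Li]/C(CC)=C\[C@@H](C)/C=C(\C)/C=C(\C)/C=C/C=C/c1ccccc1 | intermediate
15 | lithium alkoxide from 1,2‑addition of 14 to 13, epimers at the carbinol carbon (not isolated) | [Li+].[O-]C(/C(C)=C/N(C)C)/C(CC)=C\[C@@H](C)/C=C(\C)/C=C(\C)/C=C/C=C/c1ccccc1 | intermediate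
16 | (2E,4Z,6S,7E,9E,11E,13E)‑4‑ethyl‑2,6,8,10‑tetramethyl‑14‑phenyltetradeca‑2,4,7,9,11,13‑hexaenal | O=C/C(C)=C/C(CC)=C\[C@@H](C)/C=C(\C)/C=C(\C)/C=C/C=C/c1ccccc1 | intermediate
17 | (1S,4aR,7R,7aS)‑5‑ethyl‑1,4,7‑trimethyl‑1‑[(1E,3E,5E)‑2‑methyl‑6‑phenylhexa‑1,3,5‑trienyl]‑1,4a,7,7a‑tetrahydrocyclopenta[c]pyran, trans‑fused, trienyl cis to H‑7a (not isolated) | CCC1=C[C@@H](C)[C@H]2[C@H]1C(C)=CO[C@]2(C)/C=C(\C)/C=C/C=C/c1ccccc1 | intermediate
18 | (1R,3aR,4R,5S,7aS)‑3‑ethyl‑1,4,5,7‑tetramethyl‑5‑[(1E,3E)‑4‑phenylbuta‑1,3‑dienyl]‑3a,4,5,7a‑tetrahydro‑1H‑indene‑4‑carbaldehyde | CCC1=C[C@@H](C)[C@@H]2C(C)=C[C@](C)(/C=C/C=C/c3ccccc3)[C@](C)(C=O)[C@@H]12 | intermediate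
19 | 22‑nor‑zyggomphic acid B, (1R,3aR,4R,5S,7aS)‑3‑ethyl‑1,4,5,7‑tetramethyl‑5‑[(1E,3E)‑4‑phenylbuta‑1,3‑dienyl]‑3a,4,5,7a‑tetrahydro‑1H‑indene‑4‑carboxylic acid | CCC1=C[C@@H](C)[C@@H]2C(C)=C[C@](C)(/C=C/C=C/c3ccccc3)[C@](C)(C(=O)O)[C@@H]12 | target

**Totals:** 8 steps in all. The longest linear sequence is 8 steps, and no protecting groups are used.

**Steps most likely to fail**

Step 4. The long polyene may bind rhodium too strongly, give linear or chain‑walked aldehydes, or give a lower ee than simple dienes. The product can also slip into conjugation. The fallback takes the stereocentre from the chiral pool. It sets out from ylide 2 and comes back at aldehyde 7. Commercial methyl (R)‑3‑hydroxy‑2‑methylpropanoate F1 is silylated (TBSCl, imidazole) to silyl ether ester F2. This is reduced (DIBAL‑H, −78 °C) to aldehyde F3. Two homologations with 2 give enal F4 and then dienal F5. Coupling with the anion of 5 gives tetraene silyl ether F6. Desilylation (TBAF) gives tetraenol F7, and oxidation (Dess–Martin periodinane, NaHCO3) gives 7.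

Step 5. Yields of α‑iodo ylide olefinations are modest, and the basic medium can enolise 7. The fallback sets out from 7 and comes back at hexaenal 16, so it needs neither the vinyl iodide nor an organolithium. Still–Gennari olefination with ethyl 2‑[bis(2,2,2‑trifluoroethoxy)phosphoryl]butanoate (KHMDS, 18‑crown‑6, −78 °C) gives (Z)‑enoate F8. DIBAL‑H gives allylic alcohol F9, and MnO2 gives (Z)‑enal F10. A Wittig reaction with 2 then gives 16.

Step 7. The oxadiene mode may be slow. A [1,5]‑H shift across the (Z)‑diene, or an exo (cis‑fused) cycloaddition, may compete. The fallback removes the oxadiene altogether. It sets out from 16 and comes back at target 19. Pinnick oxidation of 16 gives hexaenoic acid F11. This acid is then cyclised by a purely thermal all‑carbon intramolecular [4+2] cycloaddition (PhMe, BHT, 110 °C) directly to 19.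

**Further compounds**
F1 | step 4 | methyl (R)‑3‑hydroxy‑2‑methylpropanoate | COC(=O)[C@H](C)CO
F2 | step 4 | methyl (R)‑3‑(tert‑butyldimethylsilyloxy)‑2‑methylpropanoate | COC(=O)[C@H](C)CO[Si](C)(C)C(C)(C)C
F3 | step 4 | (R)‑3‑(tert‑butyldimethylsilyloxy)‑2‑methylpropanal | O=C[C@H](C)CO[Si](C)(C)C(C)(C)C
F4 | step 4 | (2E,4S)‑5‑(tert‑butyldimethylsilyloxy)‑2,4‑dimethylpent‑2‑enal | O=C/C(C)=C/[C@H](C)CO[Si](C)(C)C(C)(C)C
F5 | step 4 | (2E,4E,6S)‑7‑(tert‑butyldimethylsilyloxy)‑2,4,6‑trimethylhepta‑2,4‑dienal | O=C/C(C)=C/C(C)=C/[C@H](C)CO[Si](C)(C)C(C)(C)C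
F6 | step 4 | tert‑butyldimethylsilyl ether of (2S,3E,5E,7E,9E)‑2,4,6‑trimethyl‑10‑phenyldeca‑3,5,7,9‑tetraen‑1‑ol | c1ccccc1/C=C/C=C/C(C)=C/C(C)=C/[C@H](C)CO[Si](C)(C)C(C)(C)C
F7 | step 4 | (2S,3E,5E,7E,9E)‑2,4,6‑trimethyl‑10‑phenyldeca‑3,5,7,9‑tetraen‑1‑ol | c1ccccc1/C=C/C=C/C(C)=C/C(C)=C/[C@H](C)CO
F8 | step 5 | ethyl (2Z,4S,5E,7E,9E,11E)‑2‑ethyl‑4,6,8‑trimethyl‑12‑phenyldodeca‑2,5,7,9,11‑pentaenoate | CCOC(=O)/C(CC)=C\[C@@H](C)/C=C(\C)/C=C(\C)/C=C/C=C/c1ccccc1
F9 | step 5 | (2Z,4S,5E,7E,9E,11E)‑2‑ethyl‑4,6,8‑trimethyl‑12‑phenyldodeca‑2,5,7,9,11‑pentaen‑1‑ol | OC/C(CC)=C\[C@@H](C)/C=C(\C)/C=C(\C)/C=C/C=C/c1ccccc1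
F10 | step 5 | (2Z,4S,5E,7E,9E,11E)‑2‑ethyl‑4,6,8‑trimethyl‑12‑phenyldodeca‑2,5,7,9,11‑pentaenal | O=C/C(CC)=C\[C@@H](C)/C=C(\C)/C=C(\C)/C=C/C=C/c1ccccc1
F11 | step 7 | (2E,4Z,6S,7E,9E,11E,13E)‑4‑ethyl‑2,6,8,10‑tetramethyl‑14‑phenyltetradeca‑2,4,7,9,11,13‑hexaenoic acid | OC(=O)/C(C)=C/C(CC)=C\[C@@H](C)/C=C(\C)/C=C(\C)/C=C/C=C/c1ccccc1
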